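**Assumption:** sodium danshensu (sodium (R)-3-(3,4-dihydroxyphenyl)lactate, "salvianic acid A sodium") is bought as the natural (R)-enantiomer and supplies the only stereocentre.

## Retrosynthetic overview

1. Eritrichin ⇒ global hydrogenolysis of a heptabenzyl precursor ⇒ ester disconnection into naphthoic acid 7 and tribenzyl (R)-danshensu 9.
2. Acid 7 ⇒ oxidative decarboxylation/aromatisation of 1-aryl-1,2-dihydronaphthalene-2,3-dicarboxylic acid 6; the sp3 carboxyl is traceless.
3. 6 ⇒ photochemical 6π-electrocyclisation/[1,5]-H shift of the C2-symmetric (E,E)-bis(arylidene)succinic acid 5. One aryl ring is dearomatised and becomes the naphthalene, its twin becomes the 4-aryl group, and the two carboxyls become different.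
4. 5 ⇒ double Stobbe condensation of diethyl succinate with two molecules of 3,4-bis(benzyloxy)benzaldehyde, made from protocatechualdehyde.
5. Ring order: the only ring built is the second carbocycle of the naphthalene (closed in step 3, aromatised in step 4); all catechol rings are bought.

## Route

**Step 1**
Reactants: 1, 3,4-dihydroxybenzaldehyde (protocatechualdehyde); 2, benzyl bromide
Product: 3, 3,4-bis(benzyloxy)benzaldehyde
Conditions: BnBr (2.3 equiv), K2CO3, DMF, 60 °C, N2
Reagents that add atoms: benzyl bromide (2), BrCc1ccccc1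
Why: Williamson ether synthesis on both phenols; the aldehyde is inert to carbonate.

**Step 2**
Reactants: 3, 3,4-bis(benzyloxy)benzaldehyde (2.2 equiv); 4, diethyl succinate
Product: 5, (2E,3E)-2,3-bis[3,4-bis(benzyloxy)benzylidene]butanedioic acid (C2-symmetric)
Conditions: NaOEt (3 equiv), EtOH, reflux; then aq NaOH, reflux; HCl
Reagents that add atoms: diethyl succinate (4), CCOC(=O)CCC(=O)OCC; sodium hydroxide, [Na+].[OH-] (carboxyl oxygen on saponification)
Why: One-pot double Stobbe condensation (the classical dibenzylidenesuccinic acid synthesis) via paraconic-ester lactone intermediates; the thermodynamic E,E isomer (aryl trans to CO2H) is obtained and crystallised.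

**Step 3**
Reactants: 5, (E,E)-bis(arylidene)succinic acid
Product: 6, rac-cis-1-[3,4-bis(benzyloxy)phenyl]-6,7-bis(benzyloxy)-1,2-dihydronaphthalene-2,3-dicarboxylic acid
Conditions: hν (365 nm LED or Pyrex-filtered Hg lamp), degassed THF–MeOH, ca. 5 mM, N2, rt
Reagents that add atoms: none
Why: Photochemical conrotatory 6π-electrocyclisation of the aryl-diene (fulgide-type) gives a dearomatised 1,8a-dihydronaphthalene, and a suprafacial thermal [1,5]-H shift (C8a to C2) restores the benzene ring. Closure occurs at the unhindered C6 of the aryl ring, E/Z photoisomers funnel to the same product, and the two racemic stereocentres are destroyed in step 4.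

**Step 4**
Reactants: 6, dihydronaphthalene diacid
Product: 7, 6,7-bis(benzyloxy)-4-[3,4-bis(benzyloxy)phenyl]naphthalene-2-carboxylic acid
Conditions: Pb(OAc)4 (1.3 equiv), Cu(OAc)2 (10 mol %), pyridine, PhH, 80 °C, N2
Reagents that add atoms: none
Why: Kochi-type oxidative decarboxylation, the standard way to aromatise dihydroarene carboxylic acids: only the sp3 C2–CO2H can fragment, giving an allylic/benzylic radical that is oxidised by Cu(II) and loses H-1 to aromatise. The vinylic C3–CO2H cannot decarboxylate and is retained.

**Step 5**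
Reactants: 8, sodium (R)-3-(3,4-dihydroxyphenyl)-2-hydroxypropanoate (sodium danshensu); 2, benzyl bromide
Product: 9, benzyl (R)-3-[3,4-bis(benzyloxy)phenyl]-2-hydroxypropanoate
Conditions: BnBr (3.3 equiv), K2CO3, DMF, rt, N2 (degassed)
Reagents that add atoms: benzyl bromide (2), BrCc1ccccc1
Why: O-alkylation of the carboxylate and both phenoxides (Williamson/carboxylate SN2); the secondary alcohol is not deprotonated by carbonate, and the stereocentre (chiral pool, R) is not enolised at rt.

**Step 6**
Reactants: 7, naphthoic acid; 9, tribenzyl (R)-danshensu (1.1 equiv)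
Product: 10, benzyl (R)-3-[3,4-bis(benzyloxy)phenyl]-2-({6,7-bis(benzyloxy)-4-[3,4-bis(benzyloxy)phenyl]naphthalene-2-carbonyl}oxy)propanoate
Conditions: EDC·HCl, DMAP, CH2Cl2, 0 °C to rt
Reagents that add atoms: none
Why: Steglich esterification acylates the alcohol oxygen without touching the C–O bond of the stereocentre, so the R configuration is retained.

**Step 7**
Reactants: 10, heptabenzyl eritrichin
Product: 11, eritrichin
Conditions: H2 (1 atm), 10% Pd/C, THF–MeOH, rt; filter under Ar
Reagents that add atoms: none
Why: Hydrogenolysis cleaves six benzyl ethers and the benzyl ester; the naphthalene, the non-benzylic secondary ester and the stereocentre are inert under these conditions.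

## Compound list

1 | 3,4-dihydroxybenzaldehyde | O=Cc1ccc(O)c(O)c1 | starting material
2 | benzyl bromide | BrCc1ccccc1 | starting material
3 | 3,4-bis(benzyloxy)benzaldehyde | O=Cc1ccc(OCc2ccccc2)c(OCc2ccccc2)c1 | intermediate
4 | diethyl succinate | CCOC(=O)CCC(=O)OCC | starting material
5 | (2E,3E)-2,3-bis[3,4-bis(benzyloxy)benzylidene]butanedioic acid | O=C(O)C(=C/c1ccc(OCc2ccccc2)c(OCc2ccccc2)c1)/C(=C\c1ccc(OCc2ccccc2)c(OCc2ccccc2)c1)C(=O)O | intermediate
6 | rac-cis-1-[3,4-bis(benzyloxy)phenyl]-6,7-bis(benzyloxy)-1,2-dihydronaphthalene-2,3-dicarboxylic acid (relative configuration shown) | O=C(O)C1=Cc2cc(OCc3ccccc3)c(OCc3ccccc3)cc2[C@H](c2ccc(OCc3ccccc3)c(OCc3ccccc3)c2)[C@@H]1C(=O)O | intermediate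
7 | 6,7-bis(benzyloxy)-4-[3,4-bis(benzyloxy)phenyl]naphthalene-2-carboxylic acid | O=C(O)c1cc(-c2ccc(OCc3ccccc3)c(OCc3ccccc3)c2)c2cc(OCc3ccccc3)c(OCc3ccccc3)cc2c1 | intermediate
8 | sodium (R)-3-(3,4-dihydroxyphenyl)-2-hydroxypropanoate | O[C@H](Cc1ccc(O)c(O)c1)C(=O)[O-].[Na+] | starting material
9 | benzyl (R)-3-[3,4-bis(benzyloxy)phenyl]-2-hydroxypropanoate | O[C@H](Cc1ccc(OCc2ccccc2)c(OCc2ccccc2)c1)C(=O)OCc1ccccc1 | intermediate
10 | heptabenzyl eritrichin (benzyl ester, hexabenzyl ether) | O=C(O[C@H](Cc1ccc(OCc2ccccc2)c(OCc2ccccc2)c1)C(=O)OCc1ccccc1)c1cc(-c2ccc(OCc3ccccc3)c(OCc3ccccc3)c2)c2cc(OCc3ccccc3)c(OCc3ccccc3)cc2c1 | intermediate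
11 | eritrichin | O=C(O[C@H](Cc1ccc(O)c(O)c1)C(=O)O)c1cc(-c2ccc(O)c(O)c2)c2cc(O)c(O)cc2c1 | target

## Summary

**Total steps:** 7
**Longest linear sequence:** 6 (steps 1, 2, 3, 4, 6, 7); step 5 is a one-step side branch.

**Steps most likely to fail, with fallbacks:**

- **Step 3 (photocyclisation).** Risks are E/Z photostationary mixtures, some closure at the hindered C2 position, and secondary photochemistry of 6. Fallback: replace the pericyclic closure by an ionic one. Make dimethyl (E,E)-bis(3,4-dimethoxybenzylidene)succinate from veratraldehyde and cyclise with TfOH (cationic Friedel–Crafts closure para to OMe). Saponify, decarboxylate as in step 4, then exchange OMe for OBn on the robust naphthoic acid (BBr3; BnBr/K2CO3; LiOH) before coupling.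
- **Step 4 (oxidative decarboxylation).** Risks are competing simple dehydrogenation to the naphthalene-2,3-diacid and oxidation of the electron-rich rings. Fallback: dehydrogenate 6 deliberately (DDQ) to the 1-arylnaphthalene-2,3-dicarboxylic acid, then remove the carboxyl next to the aryl group (twisted, flanked on both sides) by Ag- or Cu-catalysed protodecarboxylation. This is done before the stereocentre is introduced.
- **Step 2 (one-pot double Stobbe).** Risks are stopping at the mono-arylidene half-ester and E/Z mixtures. Fallback: build the diene C–C bond instead by Ni(0)/Zn reductive homocoupling of ethyl (Z)-2-bromo-3-[3,4-bis(benzyloxy)phenyl]acrylate (from 3 and Ph3P=C(Br)CO2Et), then saponify to 5.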